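The cyclobutane is disconnected at C1–C2 and C2–C3. Ring carbon C2 carries only H, one bithienylethynyl arm and these two ring bonds, so it can originate from the formyl carbon of a bithienyl ynal, while a cyclopropylidene unit delivers C1, C3 and C4. In a single operation a sulfonium cyclopropylide adds to the aldehyde and the resulting oxaspiropentane ring-expands, creating the four-membered ring with a ketone at C1 as the handle for the second arm. The precursor is simply 3-(2,2'-bithiophen-5-yl)prop-2-ynal. Because the target is the meso cis isomer, racemic material suffices and only the relative configuration at C1 must be controlled afterwards.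

Key step: step 3

Remark on the chemistry: the target SMILES encodes the cis-(1R,2S) meso cyclobutane, so all chiral intermediates are racemates; 7, 8 and 9 have one stereocentre and are written without a descriptor, and for 10–13 and the F compounds the SMILES shows one enantiomer of the racemic cis compound. Ring numbering: C1 is the ketone carbon of 8 and carries the arm installed last, C2 carries the first arm, C3 and C4 are the CH2 groups.

Step 1
Reactants: 1 5-bromo-2,2'-bithiophene; 2 prop-2-yn-1-ol (propargyl alcohol)
Product: 3 3-(2,2'-bithiophen-5-yl)prop-2-yn-1-ol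
Conditions: PdCl2(PPh3)2 (cat.), CuI (cat.), Et3N, THF, 50 °C, degassed
Reagents that add atoms: none
Why: Sonogashira coupling, in which zerovalent palladium formed in situ inserts into the thienyl C–Br bond and the copper acetylide of 2 transmetalates, the free hydroxyl being tolerated.

Step 2
Reactants: 3 3-(2,2'-bithiophen-5-yl)prop-2-yn-1-ol
Product: 4 3-(2,2'-bithiophen-5-yl)prop-2-ynal
Conditions: activated MnO2 (excess), CH2Cl2, rt
Reagents that add atoms: none
Why: MnO2 oxidation of a propargylic alcohol, which should stop cleanly at the ynal and leave the thiophene sulfur atoms and the triple bond untouched.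

Step 3
Reactants: 4 3-(2,2'-bithiophen-5-yl)prop-2-ynal; 5 cyclopropyldiphenylsulfonium tetrafluoroborate
Product: 8 2-[(2,2'-bithiophen-5-yl)ethynyl]cyclobutan-1-one (racemic), via diphenylsulfonium cyclopropylide 6 (not isolated), via oxaspiropentane 7 (not isolated)
Conditions: 5 (slight excess over base), KN(SiMe3)2, DME, −45 °C; then 4, −45 → 0 °C; then LiBF4, 0 °C → rt
Reagents that add atoms: none
Why: Ylide 6, formed by deprotonating 5, should add through its carbanionic carbon to the formyl carbon of 4 (making C1–C2), and the betaine alkoxide then expels diphenyl sulfide to close the oxirane of 7 by a 3-exo-tet displacement. LiBF4 should ionise the oxirane C–O bond at C2, where the cation is propargylic, cyclopropylcarbinyl and conjugated to the bithienyl donor, and a 1,2-shift of a cyclopropane CH2 to C2 (making C2–C3) closes the cyclobutanone by ring expansion, not by cyclisation of a chain, as the oxygen becomes the C1 carbonyl. The closest known reaction type is the spiroannulation of aldehydes and ketones by sulfonium cyclopropylides, a Corey–Chaykovsky epoxidation followed by a semipinacol-type oxaspiropentane-to-cyclobutanone rearrangement. The single new stereocentre C2 is formed without control, which is acceptable because 8 is needed only as the racemate and the target is meso. The step needs 1,2- instead of 1,4-addition, which the hard unstabilised ylide, the low temperature and the high electrophilicity of the formyl group should secure, and it needs ionisation at C2 and not at the spiro carbon, which the propargylic stabilisation and the instability of a cyclopropyl cation should secure. Relief of the strain of two three-membered rings drives the sequence to the four-membered ketone.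

Step 4
Reactants: 8 2-[(2,2'-bithiophen-5-yl)ethynyl]cyclobutan-1-one (racemic)
Product: 9 5-[(2-methylidenecyclobutyl)ethynyl]-2,2'-bithiophene (racemic)
Conditions: Zn, CH2Br2, TiCl4 (reagent pre-formed in THF), CH2Cl2, 0 °C → rt
Reagents that add atoms: dibromomethane, BrCBr (the methylidene carbon)
Why: Lombardo methylenation, whose non-basic, oxophilic gem-dimetallic methylene reagent should convert the strained, easily enolised ketone into the exocyclic alkene without deprotonating the doubly activated C2–H and without touching the alkyne or the thiophenes.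

Step 5
Reactants: 9 5-[(2-methylidenecyclobutyl)ethynyl]-2,2'-bithiophene (racemic)
Product: 11 {cis-2-[(2,2'-bithiophen-5-yl)ethynyl]cyclobutyl}methanol (racemic), via B-alkyl-9-BBN adduct 10 (not isolated)
Conditions: 9-BBN, THF, 0 °C → rt; then NaOH, H2O2, 0 °C
Reagents that add atoms: hydrogen peroxide, OO (oxygen of the alcohol); 9-BBN, B1C2CCCC1CCC2 (boron cage, retained only in 10)
Why: Hydroboration–oxidation, in which 9-BBN should add to the 1,1-disubstituted alkene far faster than to the internal alkyne, place boron on the exocyclic carbon and deliver hydrogen to C1 from the ring face opposite the C2 arm, so that the CH2B group and, after oxidation with retention, the CH2OH group stand cis to the arm (substrate control of the new C1 stereocentre).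

Step 6
Reactants: 11 {cis-2-[(2,2'-bithiophen-5-yl)ethynyl]cyclobutyl}methanol (racemic)
Product: 12 cis-2-[(2,2'-bithiophen-5-yl)ethynyl]cyclobutane-1-carbaldehyde (racemic)
Conditions: Dess–Martin periodinane, pyridine, CH2Cl2, 0 °C → rt
Reagents that add atoms: none
Why: Dess–Martin oxidation under pyridine buffering is near neutral and fast, so the primary alcohol should give the aldehyde without epimerisation at C1 and without oxidation of the electron-rich bithiophene.

Step 7
Reactants: 12 cis-2-[(2,2'-bithiophen-5-yl)ethynyl]cyclobutane-1-carbaldehyde (racemic)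
Product: 13 5-[(cis-2-ethynylcyclobutyl)ethynyl]-2,2'-bithiophene (racemic)
Conditions: dimethyl (1-diazo-2-oxopropyl)phosphonate, K2CO3, MeOH/THF, 0 °C → rt
Reagents that add atoms: dimethyl (1-diazo-2-oxopropyl)phosphonate, CC(=O)C(=[N+]=[N-])P(=O)(OC)OC (the terminal alkyne carbon)
Why: Seyferth–Gilbert homologation in its Ohira–Bestmann form, in which the diazomethylphosphonate anion released by methanolysis olefinates the aldehyde and the diazoalkene loses N2 with a 1,2-hydrogen shift to the terminal alkyne; C1 keeps its configuration because exocyclic enolisation of a cyclobutane carbaldehyde is slow under cold carbonate.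

Step 8
Reactants: 13 5-[(cis-2-ethynylcyclobutyl)ethynyl]-2,2'-bithiophene (racemic); 1 5-bromo-2,2'-bithiophene
Product: 14 isocardopatine (cis-1,2-bis[(2,2'-bithiophen-5-yl)ethynyl]cyclobutane)
Conditions: Pd(PPh3)4 (cat.), CuI (cat.), Et3N, THF, 50 °C, degassed
Reagents that add atoms: none
Why: Sonogashira coupling of the terminal alkyne with the same thienyl bromide used in step 1; neither propargylic ring C–H is acidic enough for the amine and the temperature stays far below that of any pericyclic reorganisation, so the cis arrangement should carry through to the meso target.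

Compound list
1 | 5-bromo-2,2'-bithiophene | Brc1ccc(-c2cccs2)s1 | starting material
2 | prop-2-yn-1-ol (propargyl alcohol) | OCC#C | starting material
3 | 3-(2,2'-bithiophen-5-yl)prop-2-yn-1-ol | OCC#Cc1ccc(-c2cccs2)s1 | intermediate
4 | 3-(2,2'-bithiophen-5-yl)prop-2-ynal | O=CC#Cc1ccc(-c2cccs2)s1 | intermediate
5 | cyclopropyldiphenylsulfonium tetrafluoroborate | C1CC1[S+](c1ccccc1)c1ccccc1.F[B-](F)(F)F | starting material
6 | diphenylsulfonium cyclopropylide | C1C[C-]1[S+](c1ccccc1)c1ccccc1 | intermediate
7 | 2-[(2,2'-bithiophen-5-yl)ethynyl]-1-oxaspiro[2.2]pentane (racemic) | C1CC12OC2C#Cc1ccc(-c2cccs2)s1 | intermediate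
8 | 2-[(2,2'-bithiophen-5-yl)ethynyl]cyclobutan-1-one (racemic) | O=C1CCC1C#Cc1ccc(-c2cccs2)s1 | intermediate
9 | 5-[(2-methylidenecyclobutyl)ethynyl]-2,2'-bithiophene (racemic) | C=C1CCC1C#Cc1ccc(-c2cccs2)s1 | intermediate
10 | 9-({cis-2-[(2,2'-bithiophen-5-yl)ethynyl]cyclobutyl}methyl)-9-borabicyclo[3.3.1]nonane (racemic) | C(B3C4CCCC3CCC4)[C@@H]1CC[C@@H]1C#Cc1ccc(-c2cccs2)s1 | intermediate
11 | {cis-2-[(2,2'-bithiophen-5-yl)ethynyl]cyclobutyl}methanol, (1R*,2S*), racemic | OC[C@@H]1CC[C@@H]1C#Cc1ccc(-c2cccs2)s1 | intermediate
12 | cis-2-[(2,2'-bithiophen-5-yl)ethynyl]cyclobutane-1-carbaldehyde, (1R*,2S*), racemic | O=C[C@@H]1CC[C@@H]1C#Cc1ccc(-c2cccs2)s1 | intermediate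
13 | 5-[(cis-2-ethynylcyclobutyl)ethynyl]-2,2'-bithiophene, racemic | C#C[C@@H]1CC[C@@H]1C#Cc1ccc(-c2cccs2)s1 | intermediate
14 | isocardopatine, 5,5''-{[(1R,2S)-cyclobutane-1,2-diyl]di(ethyne-2,1-diyl)}bis(2,2'-bithiophene), cis, meso | C(#C[C@@H]1CC[C@@H]1C#Cc1ccc(-c2cccs2)s1)c1ccc(-c2cccs2)s1 | target

Total step count: 8
Longest linear sequence: 8 steps (1 → 3 → 4 → 8 → 9 → 11 → 12 → 13 → 14); 5 and the second portion of 1 enter as purchased materials.

Steps most likely to fail

Step 3. The ynal may be lost to conjugate addition of the ylide or to base-induced deformylation, or the thermally labile ylide may decay before it adds. The fallback sets out from 4 and comes back to the route at 8. Cyclopropyl phenyl sulfide is lithiated (n-BuLi, THF, 0 °C) and added to 4 at −78 °C, which should give the carbinol 3-(2,2'-bithiophen-5-yl)-1-[1-(phenylsulfanyl)cyclopropyl]prop-2-yn-1-ol F1. p-TsOH in wet benzene (or aqueous HBF4 in ether) should then ionise the propargylic alcohol, the cyclopropane bond migrates to the cationic carbon, and the sulfur-stabilised cyclobutyl cation is hydrolysed to 8 with loss of benzenethiol.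

Step 5. Facial selectivity of the hydroboration may be poor because the slim, linear alkynyl arm shields its ring face only weakly, and the triple bond may compete for the borane. The fallback sets out from 9 and comes back at 11. Treatment of 9 with Co2(CO)8 (CH2Cl2, rt) should give the hexacarbonyldicobalt alkyne complex F2, in which the arm has become a bulky cluster and the triple bond is masked. 9-BBN should then add from the face opposite the cluster to give the complexed B-alkyl-9-BBN adduct F3, and NaBO3·4H2O (THF/H2O) should give the complexed cis-alcohol F4. Fe(NO3)3·9H2O in ethanol at 0 °C, too weak an oxidant in this medium to attack the bithiophene, should strip the cobalt and return 11.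

Step 7. Carbonate in methanol may epimerise the cis-aldehyde at C1 before the homologation captures it. The fallback sets out from 12 and comes back at 13. CBr4/PPh3 (CH2Cl2, 0 °C) should convert 12 under non-basic conditions into the cis-dibromoalkene 5-{[cis-2-(2,2-dibromoethenyl)cyclobutyl]ethynyl}-2,2'-bithiophene F5, which can no longer epimerise. n-BuLi (2 equiv, THF, −78 °C) followed by aqueous NH4Cl should then give 13 by bromine–lithium exchange, carbenoid 1,2-hydrogen shift and protonation of the lithium acetylide (Corey–Fuchs sequence); the aqueous quench also reprotonates any lithiated thiophene.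

Further compounds
F1 | step 3 | 3-(2,2'-bithiophen-5-yl)-1-[1-(phenylsulfanyl)cyclopropyl]prop-2-yn-1-ol (racemic) | OC(C#Cc1ccc(-c2cccs2)s1)C1(Sc2ccccc2)CC1
F2 | step 5 | hexacarbonyldicobalt alkyne complex of 9 (racemic) | C=C1CCC1[C]23[C]4(c5ccc(-c6cccs6)s5)[Co]2(=C=O)(=C=O)(=C=O)[Co]34(=C=O)(=C=O)=C=O
F3 | step 5 | hexacarbonyldicobalt alkyne complex of the cis B-alkyl-9-BBN adduct (racemic) | C(B7C8CCCC7CCC8)[C@@H]1CC[C@@H]1[C]23[C]4(c5ccc(-c6cccs6)s5)[Co]2(=C=O)(=C=O)(=C=O)[Co]34(=C=O)(=C=O)=C=O
F4 | step 5 | hexacarbonyldicobalt alkyne complex of cis-alcohol 11 (racemic) | OC[C@@H]1CC[C@@H]1[C]23[C]4(c5ccc(-c6cccs6)s5)[Co]2(=C=O)(=C=O)(=C=O)[Co]34(=C=O)(=C=O)=C=O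
F5 | step 7 | 5-{[cis-2-(2,2-dibromoethenyl)cyclobutyl]ethynyl}-2,2'-bithiophene (racemic) | BrC(Br)=C[C@@H]1CC[C@@H]1C#Cc1ccc(-c2cccs2)s1
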